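**Plan**

- Retrosynthesis: the three O–Si bonds are cut last. The C3=C4 alkene is traced to a chroman with a phenylsulfanyl group at C4. C2–C3 and C4–C4a are then cut together, which leaves aryl enol ether 15 and phenyl vinyl sulfide 16. Enol ether 15 goes back through its C=CH2 bond and the acyl C–O bond to phenol 7 and acid 13, and these go back through C=C cuts to simple aldehydes.
- Enabling feature: the ether oxygen O1 joins ring carbon C8a to the fully substituted C2. A cation at C2 is therefore an aryl oxocarbenium ion whose O1=C2 and C8a=C4a π bonds form a cationic 2-oxadiene. An electron-rich two-carbon alkene can bond to C2 and to the free ortho carbon C4a in one operation (formal [4+2]).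
- Forward order: bibenzyl phenol 7 (both benzene rings bought, bridge by Wittig olefination and hydrogenation), side-chain acid 13, ester 14, methylenation to 15. The pyran ring is the only ring made. Sulfoxide elimination then removes the sulfur helper and installs C3=C4, and desilylation ends the route.
- Stereochemistry: the (E) alkene comes from a stabilised ylide. The single stereocentre C2 (S) is created in the ring-forming step under control of a chiral counter-anion, and its methyl group arises by protonation of the enol ether CH2. The C2–O1 bond exists beforehand and is not broken afterwards; later steps stay at or below 70 °C in the dark to avoid electrocyclic ring opening.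

Key step: step 11

Remark: TBS = tert-butyldimethylsilyl. The sense of induction of the chiral acid in step 11 cannot be fixed in advance, so the route is written for the acid enantiomer that gives the (2S) product.

**Route**

Step 1
Reactants: 1 2,3-dihydroxybenzaldehyde
Product: 2 2,3-bis(TBSO)benzaldehyde
Conditions: TBSCl, imidazole, DMF, rt
Reagents that add atoms: tert-butyldimethylsilyl chloride, CC(C)(C)[Si](C)(C)Cl
Why: Imidazole-assisted silylation of both phenols masks the catechol with groups that should survive ylide base, hydrogenation, methylenation and acid and fall to fluoride at the end.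

Step 2
Reactants: 3 4-(benzyloxy)benzyl chloride
Product: 4 [4-(benzyloxy)benzyl]triphenylphosphonium chloride
Conditions: PPh3, toluene, reflux
Reagents that add atoms: triphenylphosphine, c1ccc(cc1)P(c1ccccc1)c1ccccc1
Why: SN2 quaternisation of the phosphine by the benzylic chloride gives the Wittig salt.

Step 3
Reactants: 4 [4-(benzyloxy)benzyl]triphenylphosphonium chloride; 2 2,3-bis(TBSO)benzaldehyde
Product: 6 1-(benzyloxy)-4-{2-[2,3-bis(TBSO)phenyl]ethenyl}benzene (E/Z mixture), via phosphorus ylide 5 (not isolated)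
Conditions: NaN(SiMe3)2, THF, 0 °C; then 2, 0 °C to rt
Reagents that add atoms: none
Why: Wittig olefination of the semi-stabilised benzylic ylide with the aryl aldehyde forms the two-carbon bridge, and the alkene geometry is irrelevant because the alkene is hydrogenated next.

Step 4
Reactants: 6 1-(benzyloxy)-4-{2-[2,3-bis(TBSO)phenyl]ethenyl}benzene
Product: 7 4-{2-[2,3-bis(TBSO)phenyl]ethyl}phenol
Conditions: H2 (1 atm), 10 % Pd/C, EtOAc, rt
Reagents that add atoms: none
Why: Heterogeneous catalytic hydrogenation should saturate the stilbene and hydrogenolyse the benzyl ether in one operation while the aryl silyl ethers stay intact.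

Step 5
Reactants: 8 methyl 4-oxobutanoate; 9 2-(triphenylphosphoranylidene)propanal
Product: 10 methyl (4E)-5-methyl-6-oxohex-4-enoate
Conditions: toluene, 80 °C
Reagents that add atoms: none
Why: Wittig olefination with the formyl-stabilised ylide is E-selective and should stop after one addition because the product enal is conjugated and α-branched; this sets the (E) alkene of the side chain.

Step 6
Reactants: 10 methyl (4E)-5-methyl-6-oxohex-4-enoate
Product: 11 methyl (4E)-6-hydroxy-5-methylhex-4-enoate
Conditions: NaBH4, CeCl3·7H2O, MeOH, 0 °C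
Reagents that add atoms: none
Why: Luche 1,2-reduction of the enal gives the allylic alcohol and leaves the ester and the alkene untouched.

Step 7
Reactants: 11 methyl (4E)-6-hydroxy-5-methylhex-4-enoate
Product: 12 methyl (4E)-6-(TBSO)-5-methylhex-4-enoate
Conditions: TBSCl, imidazole, CH2Cl2, rt
Reagents that add atoms: tert-butyldimethylsilyl chloride, CC(C)(C)[Si](C)(C)Cl
Why: Silyl ether formation protects the primary allylic alcohol against the carbodiimide, the titanium reagent and the acid of later steps.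

Step 8
Reactants: 12 methyl (4E)-6-(TBSO)-5-methylhex-4-enoate
Product: 13 (4E)-6-(TBSO)-5-methylhex-4-enoic acid
Conditions: LiOH·H2O, THF/H2O, rt; cold dilute HCl to pH 4
Reagents that add atoms: lithium hydroxide, [Li+].[OH-]
Why: Saponification of the methyl ester under conditions that a primary silyl ether and a trisubstituted alkene tolerate.

Step 9
Reactants: 7 4-{2-[2,3-bis(TBSO)phenyl]ethyl}phenol; 13 (4E)-6-(TBSO)-5-methylhex-4-enoic acid
Product: 14 4-{2-[2,3-bis(TBSO)phenyl]ethyl}phenyl (4E)-6-(TBSO)-5-methylhex-4-enoate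
Conditions: DCC, DMAP (cat.), CH2Cl2, 0 °C to rt
Reagents that add atoms: none
Why: Steglich esterification (carbodiimide activation, acyl transfer by DMAP) joins the two fragments at the only free hydroxyl group and creates the future O1–C2 bond.

Step 10
Reactants: 14 4-{2-[2,3-bis(TBSO)phenyl]ethyl}phenyl (4E)-6-(TBSO)-5-methylhex-4-enoate
Product: 15 (2E)-6-(4-{2-[2,3-bis(TBSO)phenyl]ethyl}phenoxy)-2-methylhepta-2,6-dien-1-yl TBS ether
Conditions: Cp2TiMe2 (3 equiv), toluene/THF, 65 °C, dark; filtration through basic alumina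
Reagents that add atoms: dimethyltitanocene, C[Ti](C)(C1C=CC=C1)C1C=CC=C1
Why: Petasis methylenation (Cp2Ti=CH2 adds across the ester C=O and cycloreverts) converts the aryl ester into the 1,1-disubstituted aryl enol ether under neutral conditions that spare silyl ethers and the alkene.

Step 11
Reactants: 15 (2E)-6-(4-{2-[2,3-bis(TBSO)phenyl]ethyl}phenoxy)-2-methylhepta-2,6-dien-1-yl TBS ether; 16 phenyl vinyl sulfide
Product: 19 (2S)-6-{2-[2,3-bis(TBSO)phenyl]ethyl}-2-methyl-4-(phenylsulfanyl)-2-[(3E)-4-methyl-5-(TBSO)pent-3-en-1-yl]chromane (C4 epimer mixture), via aryl oxocarbenium ion 17 (not isolated), via thionium ion 18 (not isolated)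
Conditions: imidodiphosphorimidate acid HN[P(=NSO2CF3)(O2R)]2 (O2R = 3,3'-bis[3,5-bis(trifluoromethyl)phenyl]-1,1'-binaphthalene-2,2'-diolate; 5 mol %) of the handedness that delivers (2S)-19, 5 Å molecular sieves, toluene, −60 °C; 15 added over 6 h to 16 (3 equiv)
Reagents that add atoms: none
Why: Proposed new method: the confined chiral acid should protonate the exocyclic CH2 of enol ether 15 (which thereby becomes the C2 methyl group) to give aryl oxocarbenium ion 17, whose O1=C2 and C8a=C4a π bonds act as a cationic 2-oxadiene; the terminal carbon of alkene 16 then bonds to C2, the resulting thionium ion 18 is captured by the ortho carbon C4a, and loss of the ring proton restores the arene and the acid. The closest known reaction types are the Lewis-acid-promoted oxa-Povarov reaction of aryl oxocarbenium ions with alkenes, the Povarov reaction with vinyl sulfides, and counter-anion-directed additions to aliphatic oxocarbenium ions with imidodiphosphorimidate acids; their combination on a ketone-derived aryl oxocarbenium ion is the new element. The pyran ring closes by a stepwise formal [4+2] cycloaddition whose second bond is a 6-exo-trig cation–arene (Friedel–Crafts) closure onto the thionium carbon. The C2 stereocentre is set under catalyst control, the chiral anion of the contact ion pair shielding one face of the planar cation and distinguishing the methyl group from the longer chain, whereas C4 forms without control and is erased in step 12. The step needs protonation of the enol ether (the most basic π bond, giving a tertiary oxygen-stabilised cation) in preference to the trisubstituted alkene and to 16, and ring closure in preference to oligomerisation: the para position is blocked by the ethylene bridge, the two ortho positions are equivalent, the distal alkene could reach C2 only through a four-membered ring, and slow addition of 15 to excess 16 keeps the cation concentration low.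

Step 12
Reactants: 19 (2S)-6-{2-[2,3-bis(TBSO)phenyl]ethyl}-2-methyl-4-(phenylsulfanyl)-2-[(3E)-4-methyl-5-(TBSO)pent-3-en-1-yl]chromane
Product: 21 (2S)-6-{2-[2,3-bis(TBSO)phenyl]ethyl}-2-methyl-2-[(3E)-4-methyl-5-(TBSO)pent-3-en-1-yl]-2H-chromene, via C4 sulfoxide 20 (not isolated)
Conditions: mCPBA (1.0 equiv), CH2Cl2, −78 °C; aq. NaHCO3 wash; then toluene, Et3N, 70 °C, dark
Reagents that add atoms: none
Why: Chemoselective S-oxidation at low temperature followed by thermal syn-elimination of the benzylic sulfoxide (sulfoxide pyrolysis) should give the C3=C4 alkene, since only C3 offers β-hydrogens, and C2 is not involved.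

Step 13
Reactants: 21 (2S)-6-{2-[2,3-bis(TBSO)phenyl]ethyl}-2-methyl-2-[(3E)-4-methyl-5-(TBSO)pent-3-en-1-yl]-2H-chromene
Product: 22 3-{2-[(2S)-2-[(3E)-5-hydroxy-4-methylpent-3-en-1-yl]-2-methyl-2H-chromen-6-yl]ethyl}benzene-1,2-diol
Conditions: Bu4NF, AcOH (1:1, 3.6 equiv), THF, 0 °C to rt, argon, dark
Reagents that add atoms: none
Why: Fluoride-mediated cleavage of the two aryl and one primary silyl ether, buffered with acetic acid so that the catechol is not held as its air-sensitive dianion; the stereocentre and both alkenes take no part.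

**Compound list**

1 | 2,3-dihydroxybenzaldehyde | O=Cc1cccc(O)c1O | starting material
2 | 2,3-bis[(tert-butyldimethylsilyl)oxy]benzaldehyde | O=Cc1cccc(O[Si](C)(C)C(C)(C)C)c1O[Si](C)(C)C(C)(C)C | intermediate
3 | 4-(benzyloxy)benzyl chloride | ClCc1ccc(OCc2ccccc2)cc1 | starting material
4 | [4-(benzyloxy)benzyl]triphenylphosphonium chloride | [Cl-].c1ccc(cc1)[P+](Cc1ccc(OCc2ccccc2)cc1)(c1ccccc1)c1ccccc1 | intermediate
5 | [4-(benzyloxy)benzylidene]triphenylphosphorane | c1ccc(cc1)P(=Cc1ccc(OCc2ccccc2)cc1)(c1ccccc1)c1ccccc1 | intermediate (not isolated)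
6 | 1-(benzyloxy)-4-{2-[2,3-bis(TBSO)phenyl]ethenyl}benzene, E/Z mixture | C(=Cc1cccc(O[Si](C)(C)C(C)(C)C)c1O[Si](C)(C)C(C)(C)C)c1ccc(OCc2ccccc2)cc1 | intermediate
7 | 4-{2-[2,3-bis(TBSO)phenyl]ethyl}phenol | Oc1ccc(CCc2cccc(O[Si](C)(C)C(C)(C)C)c2O[Si](C)(C)C(C)(C)C)cc1 | intermediate
8 | methyl 4-oxobutanoate | COC(=O)CCC=O | starting material
9 | 2-(triphenylphosphoranylidene)propanal | CC(C=O)=P(c1ccccc1)(c1ccccc1)c1ccccc1 | starting material
10 | methyl (4E)-5-methyl-6-oxohex-4-enoate | C/C(=C\CCC(=O)OC)C=O | intermediate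
11 | methyl (4E)-6-hydroxy-5-methylhex-4-enoate | C/C(=C\CCC(=O)OC)CO | intermediate
12 | methyl (4E)-6-[(tert-butyldimethylsilyl)oxy]-5-methylhex-4-enoate | C/C(=C\CCC(=O)OC)CO[Si](C)(C)C(C)(C)C | intermediate
13 | (4E)-6-[(tert-butyldimethylsilyl)oxy]-5-methylhex-4-enoic acid | C/C(=C\CCC(=O)O)CO[Si](C)(C)C(C)(C)C | intermediate
14 | 4-{2-[2,3-bis(TBSO)phenyl]ethyl}phenyl (4E)-6-(TBSO)-5-methylhex-4-enoate | C/C(=C\CCC(=O)Oc1ccc(CCc2cccc(O[Si](C)(C)C(C)(C)C)c2O[Si](C)(C)C(C)(C)C)cc1)CO[Si](C)(C)C(C)(C)C | intermediate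
15 | tert-butyl{[(2E)-6-(4-{2-[2,3-bis(TBSO)phenyl]ethyl}phenoxy)-2-methylhepta-2,6-dien-1-yl]oxy}dimethylsilane | C/C(=C\CCC(=C)Oc1ccc(CCc2cccc(O[Si](C)(C)C(C)(C)C)c2O[Si](C)(C)C(C)(C)C)cc1)CO[Si](C)(C)C(C)(C)C | intermediate
16 | phenyl vinyl sulfide | C=CSc1ccccc1 | starting material
17 | aryl oxocarbenium ion formed by C-protonation of 15 (ion pair with the catalyst anion) | C/C(=C\CCC(C)=[O+]c1ccc(CCc2cccc(O[Si](C)(C)C(C)(C)C)c2O[Si](C)(C)C(C)(C)C)cc1)CO[Si](C)(C)C(C)(C)C | intermediate (not isolated)
18 | (S)-thionium ion formed by addition of 16 to C2 of 17 | C/C(=C\CC[C@@](C)(CC=[S+]c1ccccc1)Oc1ccc(CCc2cccc(O[Si](C)(C)C(C)(C)C)c2O[Si](C)(C)C(C)(C)C)cc1)CO[Si](C)(C)C(C)(C)C | intermediate (not isolated)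
19 | (2S)-6-{2-[2,3-bis(TBSO)phenyl]ethyl}-2-methyl-4-(phenylsulfanyl)-2-[(3E)-4-methyl-5-(TBSO)pent-3-en-1-yl]-3,4-dihydro-2H-chromene, both C4 epimers | C/C(=C\CC[C@@]1(C)CC(Sc2ccccc2)c2cc(CCc3cccc(O[Si](C)(C)C(C)(C)C)c3O[Si](C)(C)C(C)(C)C)ccc2O1)CO[Si](C)(C)C(C)(C)C | intermediate
20 | C4 phenylsulfinyl analogue of 19 (sulfoxide, diastereomer mixture) | C/C(=C\CC[C@@]1(C)CC(S(=O)c2ccccc2)c2cc(CCc3cccc(O[Si](C)(C)C(C)(C)C)c3O[Si](C)(C)C(C)(C)C)ccc2O1)CO[Si](C)(C)C(C)(C)C | intermediate (not isolated)
21 | (2S)-6-{2-[2,3-bis(TBSO)phenyl]ethyl}-2-methyl-2-[(3E)-4-methyl-5-(TBSO)pent-3-en-1-yl]-2H-chromene | C/C(=C\CC[C@@]1(C)C=Cc2cc(CCc3cccc(O[Si](C)(C)C(C)(C)C)c3O[Si](C)(C)C(C)(C)C)ccc2O1)CO[Si](C)(C)C(C)(C)C | intermediate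
22 | 3-{2-[(2S)-2-[(3E)-5-hydroxy-4-methylpent-3-en-1-yl]-2-methyl-2H-chromen-6-yl]ethyl}benzene-1,2-diol | C/C(=C\CC[C@@]1(C)C=Cc2cc(CCc3cccc(O)c3O)ccc2O1)CO | target

**Summary**

Total step count: 13. Longest linear sequence: 9 steps (steps 5 to 13, from methyl 4-oxobutanoate 8).

Steps most likely to fail:

1. Step 11 (key step). The risks are poor facial discrimination between the methyl group and the chain at the planar cation (mobile E/Z geometry of the ion pair), self-condensation of the enol ether, and cationic oligomerisation of the vinyl sulfide. The fallback uses known chemistry, sets out from phenol 7 and returns at chromene 21.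
   - Magnesium-mediated ortho-formylation of 7 (MgCl2, Et3N, paraformaldehyde, MeCN, reflux) would give 5-{2-[2,3-bis(TBSO)phenyl]ethyl}-2-hydroxybenzaldehyde F1. Wittig methylenation (Ph3PCH3Br, NaN(SiMe3)2, THF) would give 4-{2-[2,3-bis(TBSO)phenyl]ethyl}-2-ethenylphenol F2.
   - Separately, commercial geranyl acetate would be oxidised at its E-methyl group (SeO2 cat., tBuOOH, CH2Cl2) to (2E,6E)-8-hydroxy-3,7-dimethylocta-2,6-dien-1-yl acetate F3 and silylated (TBSCl, imidazole) to (2E,6E)-8-(TBSO)-3,7-dimethylocta-2,6-dien-1-yl acetate F4. Deacetylation (K2CO3, MeOH) would give (2E,6E)-8-(TBSO)-3,7-dimethylocta-2,6-dien-1-ol F5, and ClCO2Me with pyridine would give (2E,6E)-8-(TBSO)-3,7-dimethylocta-2,6-dien-1-yl methyl carbonate F6.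
   - Asymmetric Tsuji–Trost O-allylation of F2 with F6 (Pd2(dba)3·CHCl3 as the zerovalent palladium source, chiral N,N'-(cyclohexane-1,2-diyl)bis[2-(diphenylphosphanyl)benzamide], CH2Cl2, rt) is expected to give the branched tertiary ether tert-butyl{[(2E,6S)-6-(4-{2-[2,3-bis(TBSO)phenyl]ethyl}-2-ethenylphenoxy)-2,6-dimethylocta-2,7-dien-1-yl]oxy}dimethylsilane F7. The ligand enantiomer is chosen to give the (S) centre.
   - Ring-closing metathesis between the styrene and the tertiary vinyl group (second-generation Grubbs catalyst RuCl2(=CHPh)(PCy3)(H2IMes), CH2Cl2, 40 °C) would close the pyran ring to 21. The catalyst should load at the styrene first, which disfavours closure onto the chain alkene.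

2. Step 10. The risks are incomplete methylenation, titanium-mediated cleavage of the aryl ester, and hydrolysis of the acid-labile enol ether on isolation. The fallback sets out from acid 13 and phenol 7 and returns at enol ether 15.
   - Addition of MeLi (2.2 equiv, Et2O, 0 °C) to 13 would give (5E)-7-(TBSO)-6-methylhept-5-en-2-one F8.
   - Kinetic deprotonation (LiN(iPr)2, THF, −78 °C) and trapping with PhNTf2 would give (5E)-7-(TBSO)-6-methylhepta-1,5-dien-2-yl trifluoromethanesulfonate F9.
   - Palladium-catalysed C–O coupling of F9 with 7 (Pd2(dba)3, 2-(di-tert-butylphosphanyl)biphenyl, K3PO4, toluene, 90 °C) would form the enol ether by making the O–C(vinyl) bond instead of the C=CH2 bond.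

3. Step 12. The risks are over-oxidation (sulfone, epoxidation of the trisubstituted alkene), addition of the sulfenic acid to the product, and erosion of enantiopurity by reversible electrocyclic opening of the chromene on heating. The fallback sets out from sulfide 19 and returns at 21 without heating.
   - S-Methylation (MeOTf, CH2Cl2, −20 °C) would give [(2S)-6-{2-[2,3-bis(TBSO)phenyl]ethyl}-2-methyl-2-[(3E)-4-methyl-5-(TBSO)pent-3-en-1-yl]-3,4-dihydro-2H-chromen-4-yl](methyl)phenylsulfonium trifluoromethanesulfonate F10.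
   - With K2CO3 in MeCN at rt, F10 should ionise at the benzylic C4 (cation stabilised by O1 through C8a) and lose a C3 proton to give 21, with thioanisole as the leaving group.

**Further compounds**

F1 | step 11 | 5-{2-[2,3-bis(TBSO)phenyl]ethyl}-2-hydroxybenzaldehyde | O=Cc1cc(CCc2cccc(O[Si](C)(C)C(C)(C)C)c2O[Si](C)(C)C(C)(C)C)ccc1O
F2 | step 11 | 4-{2-[2,3-bis(TBSO)phenyl]ethyl}-2-ethenylphenol | C=Cc1cc(CCc2cccc(O[Si](C)(C)C(C)(C)C)c2O[Si](C)(C)C(C)(C)C)ccc1O
F3 | step 11 | (2E,6E)-8-hydroxy-3,7-dimethylocta-2,6-dien-1-yl acetate | C/C(=C\CC/C(C)=C/COC(C)=O)CO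
F4 | step 11 | (2E,6E)-8-[(tert-butyldimethylsilyl)oxy]-3,7-dimethylocta-2,6-dien-1-yl acetate | C/C(=C\CC/C(C)=C/COC(C)=O)CO[Si](C)(C)C(C)(C)C
F5 | step 11 | (2E,6E)-8-[(tert-butyldimethylsilyl)oxy]-3,7-dimethylocta-2,6-dien-1-ol | C/C(=C\CC/C(C)=C/CO)CO[Si](C)(C)C(C)(C)C
F6 | step 11 | (2E,6E)-8-[(tert-butyldimethylsilyl)oxy]-3,7-dimethylocta-2,6-dien-1-yl methyl carbonate | C/C(=C\CC/C(C)=C/COC(=O)OC)CO[Si](C)(C)C(C)(C)C
F7 | step 11 | tert-butyl{[(2E,6S)-6-(4-{2-[2,3-bis(TBSO)phenyl]ethyl}-2-ethenylphenoxy)-2,6-dimethylocta-2,7-dien-1-yl]oxy}dimethylsilane | C/C(=C\CC[C@@](C)(C=C)Oc1ccc(CCc2cccc(O[Si](C)(C)C(C)(C)C)c2O[Si](C)(C)C(C)(C)C)cc1C=C)CO[Si](C)(C)C(C)(C)C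
F8 | step 10 | (5E)-7-[(tert-butyldimethylsilyl)oxy]-6-methylhept-5-en-2-one | C/C(=C\CCC(C)=O)CO[Si](C)(C)C(C)(C)C
F9 | step 10 | (5E)-7-[(tert-butyldimethylsilyl)oxy]-6-methylhepta-1,5-dien-2-yl trifluoromethanesulfonate | C/C(=C\CCC(=C)OS(=O)(=O)C(F)(F)F)CO[Si](C)(C)C(C)(C)C
F10 | step 12 | [(2S)-6-{2-[2,3-bis(TBSO)phenyl]ethyl}-2-methyl-2-[(3E)-4-methyl-5-(TBSO)pent-3-en-1-yl]-3,4-dihydro-2H-chromen-4-yl](methyl)phenylsulfonium trifluoromethanesulfonate | C/C(=C\CC[C@@]1(C)CC([S+](C)c2ccccc2)c2cc(CCc3cccc(O[Si](C)(C)C(C)(C)C)c3O[Si](C)(C)C(C)(C)C)ccc2O1)CO[Si](C)(C)C(C)(C)C.[O-]S(=O)(=O)C(F)(F)F
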